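**Retrosynthetic overview**

1. The plan rests on C2 of ring C: it is benzylic to ring B and bonded to O1, so O1–C2–ring B can be drawn as a ring B benzyl ether on O8a whose CH2 hydrogens lie six atoms from a carbene carbon at C3, alpha to the C4 ketone. C2–C3 is therefore cut, leading back to an alpha-diazoketone.
2. The diazoketone comes from the aryl methyl ketone by diazo transfer; the benzyl ether comes from the O8a phenol and 2,4-bis(TBSO)benzyl alcohol by Mitsunobu etherification.
3. The acetyl group (C4 and C3) is placed by ortho-lithiation of ring A between OMOM and OMe; the MOM director on O8a is then exchanged for the ring B benzyl group.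
4. The side chain grows from the formyl carbon of 2,4-dihydroxy-6-methoxybenzaldehyde, which becomes the benzylic CH2 on C6: Wittig, hydrogenation, Evans prenylation (side-chain stereocenter), MeMgBr.
5. Rings A and B are bought; ring C is the only ring made (key step). O7 is carried as a TIPS ether so that one buffered desilylation ends the route.

Key step: step 16

Assumption: one enantiomer of Rh2(PTTL)4 is taken to deliver the 2S configuration at C2; which one is not assigned in advance.

**Route**

Step 1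
Reactants: 1 2,4-dihydroxy-6-methoxybenzaldehyde
Product: 2 2-hydroxy-6-methoxy-4-(methoxymethoxy)benzaldehyde
Conditions: MOMCl (1.05 equiv), K2CO3, acetone, 0 °C → rt
Reagents that add atoms: chloromethyl methyl ether, COCCl
Why: Williamson O-alkylation is expected at the 4-OH only, because it is the more acidic, unchelated phenol while the 2-OH is tied up in a hydrogen bond to the formyl group.

Step 2
Reactants: 2 2-hydroxy-6-methoxy-4-(methoxymethoxy)benzaldehyde
Product: 3 2-methoxy-4-(methoxymethoxy)-6-(triisopropylsilyloxy)benzaldehyde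
Conditions: TIPSCl, imidazole, DMF, rt → 40 °C
Reagents that add atoms: chlorotriisopropylsilane, CC(C)[Si](Cl)(C(C)C)C(C)C
Why: Imidazole-promoted silylation of the remaining phenol installs a bulky, non-coordinating ether that later neither directs nor allows lithiation at the ring position next to it.

Step 3
Reactants: 3 2-methoxy-4-(methoxymethoxy)-6-(triisopropylsilyloxy)benzaldehyde; 4 benzyl (triphenylphosphoranylidene)acetate
Product: 5 benzyl (E)-3-[2-methoxy-4-(methoxymethoxy)-6-(triisopropylsilyloxy)phenyl]prop-2-enoate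
Conditions: toluene, 100 °C
Reagents that add atoms: none
Why: Wittig olefination with a stabilised ylide should give the (E)-cinnamate under neutral conditions that leave the MOM and TIPS ethers untouched.

Step 4
Reactants: 5 benzyl (E)-3-[2-methoxy-4-(methoxymethoxy)-6-(triisopropylsilyloxy)phenyl]prop-2-enoate
Product: 6 3-[2-methoxy-4-(methoxymethoxy)-6-(triisopropylsilyloxy)phenyl]propanoic acid
Conditions: H2 (1 atm), 10% Pd/C, EtOAc, rt
Reagents that add atoms: none
Why: Catalytic hydrogenation saturates the C=C bond and hydrogenolyses the benzyl ester in one operation, so the acid is reached without base and with the aryl MOM and TIPS ethers inert.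

Step 5
Reactants: 6 3-[2-methoxy-4-(methoxymethoxy)-6-(triisopropylsilyloxy)phenyl]propanoic acid; 7 (S)-4-benzyloxazolidin-2-one
Product: 9 (S)-4-benzyl-3-{3-[2-methoxy-4-(methoxymethoxy)-6-(triisopropylsilyloxy)phenyl]propanoyl}oxazolidin-2-one, via mixed pivalic anhydride 8 (not isolated)
Conditions: PivCl, Et3N, THF, –20 °C; then 7, LiCl, rt
Reagents that add atoms: none
Why: N-acylation of the Evans auxiliary through a mixed anhydride should occur at the less hindered, non-pivaloyl carbonyl under mild LiCl/Et3N activation.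

Step 6
Reactants: 9 (S)-4-benzyl-3-{3-[2-methoxy-4-(methoxymethoxy)-6-(triisopropylsilyloxy)phenyl]propanoyl}oxazolidin-2-one; 10 prenyl bromide (1-bromo-3-methylbut-2-ene)
Product: 12 (S)-4-benzyl-3-{(2S)-2-[2-methoxy-4-(methoxymethoxy)-6-(triisopropylsilyloxy)benzyl]-5-methylhex-4-enoyl}oxazolidin-2-one, via sodium Z-enolate 11 (not isolated)
Conditions: NaN(SiMe3)2, THF, –78 °C; then 10, –78 → –40 °C
Reagents that add atoms: none
Why: In this Evans asymmetric alkylation the chelated (Z)-enolate is prenylated on the face opposite the C4 benzyl group of the (S)-auxiliary, which sets the side-chain stereocenter as (S).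

Step 7
Reactants: 12 (S)-4-benzyl-3-{(2S)-2-[2-methoxy-4-(methoxymethoxy)-6-(triisopropylsilyloxy)benzyl]-5-methylhex-4-enoyl}oxazolidin-2-one
Product: 13 S-ethyl (2S)-2-[2-methoxy-4-(methoxymethoxy)-6-(triisopropylsilyloxy)benzyl]-5-methylhex-4-enethioate
Conditions: EtSH, n-BuLi, THF, 0 °C
Reagents that add atoms: ethanethiol, CCS
Why: Thiolate cleavage of the N-acyl oxazolidinone (nucleophilic acyl substitution at the exocyclic carbonyl) releases the auxiliary without hydroxide or alkoxide, so the aryl silyl ether and the alpha stereocenter should survive.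

Step 8
Reactants: 13 S-ethyl (2S)-2-[2-methoxy-4-(methoxymethoxy)-6-(triisopropylsilyloxy)benzyl]-5-methylhex-4-enethioate
Product: 15 (3S)-3-[2-methoxy-4-(methoxymethoxy)-6-(triisopropylsilyloxy)benzyl]-2,6-dimethylhept-5-en-2-ol, via methyl ketone 14 (not isolated)
Conditions: MeMgBr (4 equiv), CeCl3, THF, –78 → 0 °C
Reagents that add atoms: methylmagnesium bromide, C[Mg]Br
Why: Double Grignard addition to the thioester builds the dimethyl carbinol, and the organocerium modification keeps the basicity low so that the alpha stereocenter is not enolised at the ketone stage.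

Step 9
Reactants: 15 (3S)-3-[2-methoxy-4-(methoxymethoxy)-6-(triisopropylsilyloxy)benzyl]-2,6-dimethylhept-5-en-2-ol
Product: 16 triethylsilyl ether of 15 (tertiary O–SiEt3)
Conditions: TESOTf, 2,6-lutidine, CH2Cl2, –78 → 0 °C
Reagents that add atoms: triethylsilyl trifluoromethanesulfonate, CC[Si](CC)(CC)OS(=O)(=O)C(F)(F)F
Why: Silyl triflate silylation is the standard way to cap a hindered tertiary alcohol, and at low temperature with a hindered base the aryl MOM ether should not be touched.

Step 10
Reactants: 16 triethylsilyl ether of 15; 17 N-methoxy-N-methylacetamide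
Product: 19 1-[2-methoxy-6-(methoxymethoxy)-3-{(2S)-5-methyl-2-[2-(triethylsilyloxy)propan-2-yl]hex-4-en-1-yl}-4-(triisopropylsilyloxy)phenyl]ethan-1-one, via aryllithium 18 (not isolated)
Conditions: n-BuLi, TMEDA, THF, –20 → 0 °C; then 17, –78 → 0 °C
Reagents that add atoms: none
Why: In this directed ortho-metalation MOM and OMe cooperate to place lithium on the ring carbon between them, the other free position being shielded by the OTIPS group, and Weinreb ketone synthesis then delivers the acetyl group that becomes C4 and C3.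

Step 11
Reactants: 19 1-[2-methoxy-6-(methoxymethoxy)-3-{(2S)-5-methyl-2-[2-(triethylsilyloxy)propan-2-yl]hex-4-en-1-yl}-4-(triisopropylsilyloxy)phenyl]ethan-1-one
Product: 21 1-[6-hydroxy-2-methoxy-3-{(2S)-5-methyl-2-[2-(triethylsilyloxy)propan-2-yl]hex-4-en-1-yl}-4-(triisopropylsilyloxy)phenyl]ethan-1-one, via aryl trimethylsilyl ether 20 (not isolated)
Conditions: TMSOTf, 2,2'-bipyridyl, CH2Cl2, 0 °C → rt; then H2O
Reagents that add atoms: none
Why: Silyl triflate/bipyridyl cleavage of an aromatic MOM ether converts it into the aryl TMS ether, which hydrolyses on work-up, and the buffered aprotic medium is expected to spare the TES and TIPS ethers and the trisubstituted alkene.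

Step 12
Reactants: 22 2,4-dihydroxybenzaldehyde
Product: 23 2,4-bis(tert-butyldimethylsilyloxy)benzaldehyde
Conditions: TBSCl (2.4 equiv), imidazole, DMF, rt
Reagents that add atoms: tert-butyldimethylsilyl chloride, CC(C)(C)[Si](C)(C)Cl
Why: Imidazole-promoted silylation should protect both phenols, the chelated 2-OH included, under standard conditions.

Step 13
Reactants: 23 2,4-bis(tert-butyldimethylsilyloxy)benzaldehyde
Product: 24 [2,4-bis(tert-butyldimethylsilyloxy)phenyl]methanol
Conditions: NaBH4, MeOH/THF, –10 °C; aq. NH4Cl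
Reagents that add atoms: none
Why: Borohydride reduction in a protic medium at low temperature gives the benzyl alcohol while the alkoxide is protonated too quickly for aryl-to-benzyl silyl migration.

Step 14
Reactants: 21 1-[6-hydroxy-2-methoxy-3-{(2S)-5-methyl-2-[2-(triethylsilyloxy)propan-2-yl]hex-4-en-1-yl}-4-(triisopropylsilyloxy)phenyl]ethan-1-one; 24 [2,4-bis(tert-butyldimethylsilyloxy)phenyl]methanol
Product: 25 1-[6-{[2,4-bis(tert-butyldimethylsilyloxy)phenyl]methoxy}-2-methoxy-3-{(2S)-5-methyl-2-[2-(triethylsilyloxy)propan-2-yl]hex-4-en-1-yl}-4-(triisopropylsilyloxy)phenyl]ethan-1-one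
Conditions: PPh3, DIAD, THF, 0 °C → rt
Reagents that add atoms: none
Why: Mitsunobu etherification joins the acidic ortho-acyl phenol (the future O1) to the primary benzylic alcohol under neutral conditions that no silyl ether should feel, so the O1–C2 bond is made before ring closure.

Step 15
Reactants: 25 1-[6-{[2,4-bis(tert-butyldimethylsilyloxy)phenyl]methoxy}-2-methoxy-3-{(2S)-5-methyl-2-[2-(triethylsilyloxy)propan-2-yl]hex-4-en-1-yl}-4-(triisopropylsilyloxy)phenyl]ethan-1-one
Product: 27 2-diazo-1-[6-{[2,4-bis(tert-butyldimethylsilyloxy)phenyl]methoxy}-2-methoxy-3-{(2S)-5-methyl-2-[2-(triethylsilyloxy)propan-2-yl]hex-4-en-1-yl}-4-(triisopropylsilyloxy)phenyl]ethan-1-one, via trifluoroacetyl ketone 26 (not isolated)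
Conditions: LiN(SiMe3)2, THF, –78 °C; CF3CO2CH2CF3; then MsN3, Et3N, H2O, MeCN, rt
Reagents that add atoms: methanesulfonyl azide, CS(=O)(=O)N=[N+]=[N-]
Why: Detrifluoroacetylative diazo transfer (Danheiser variant of the Regitz reaction) activates the only enolisable position as a trifluoroacetyl ketone and exchanges that acyl group for the diazo group, giving the terminal alpha-diazoketone without diazomethane.

Step 16
Reactants: 27 2-diazo-1-[6-{[2,4-bis(tert-butyldimethylsilyloxy)phenyl]methoxy}-2-methoxy-3-{(2S)-5-methyl-2-[2-(triethylsilyloxy)propan-2-yl]hex-4-en-1-yl}-4-(triisopropylsilyloxy)phenyl]ethan-1-one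
Product: 28 (2S)-2-[2,4-bis(tert-butyldimethylsilyloxy)phenyl]-5-methoxy-6-{(2S)-5-methyl-2-[2-(triethylsilyloxy)propan-2-yl]hex-4-en-1-yl}-7-(triisopropylsilyloxy)chroman-4-one
Conditions: Rh2(PTTL)4 (dirhodium tetrakis[N-phthaloyl-tert-leucinate], divalent rhodium, 2 mol%, using the enantiomer that gives 28), toluene, –20 °C → rt, slow addition of 27
Reagents that add atoms: none
Why: Loss of N2 from 27 at the dirhodium core gives an electrophilic rhodium carbenoid at C3, which inserts through a concerted, hydride-transfer-like three-centre transition state into one C–H bond of the benzylic CH2 on O8a and so forms C2–C3. The reaction type is the known dirhodium-carboxylate-catalysed intramolecular C–H insertion of ortho-alkoxyaryl alpha-diazoketones to chroman-4-ones. Ring C is closed as a six-membered ring by 1,6-insertion (C3, C4, C4a, C8a, O1, C2), and C2–C3 is the only bond formed because O1–C2 is already in place. The new stereocenter C2 is set under catalyst control, the chiral pocket of the phthaloyl-tert-leucinate ligands selecting one of the two diastereotopic benzylic hydrogens while the side-chain stereocenter is too remote to interfere. The step needs C–H insertion to win over oxonium-ylide formation at O8a or at the C5 methoxy oxygen (which would lead by [1,2]-shift to a benzofuranone) and over insertion into the OCH3 group; the benzylic C–H, activated by both O1 and the electron-rich ring B, is the most hydridic site, and the bulky carboxylate ligands, the non-polar solvent and the low temperature are expected to disfavour ylide formation.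

Step 17
Reactants: 28 (2S)-2-[2,4-bis(tert-butyldimethylsilyloxy)phenyl]-5-methoxy-6-{(2S)-5-methyl-2-[2-(triethylsilyloxy)propan-2-yl]hex-4-en-1-yl}-7-(triisopropylsilyloxy)chroman-4-one
Product: 29 (2S)-2-(2,4-dihydroxyphenyl)-7-hydroxy-6-[(2S)-2-(2-hydroxypropan-2-yl)-5-methylhex-4-en-1-yl]-5-methoxychroman-4-one
Conditions: TBAF, AcOH (1:1, excess), THF, 0 °C → rt
Reagents that add atoms: none
Why: Fluoride desilylation buffered with acetic acid should remove the three aryl silyl ethers and the tertiary TES ether while the phenols stay protonated, which guards C2 against ring opening to the chalcone and avoids acid strong enough to ionise the tertiary carbinol.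

**Compound list**

1 | 2,4-dihydroxy-6-methoxybenzaldehyde | COc1cc(O)cc(O)c1C=O | starting material
2 | 2-hydroxy-6-methoxy-4-(methoxymethoxy)benzaldehyde | COc1cc(OCOC)cc(O)c1C=O | intermediate
3 | 2-methoxy-4-(methoxymethoxy)-6-(triisopropylsilyloxy)benzaldehyde | COc1cc(OCOC)cc(O[Si](C(C)C)(C(C)C)C(C)C)c1C=O | intermediate
4 | benzyl (triphenylphosphoranylidene)acetate | O=C(C=P(c1ccccc1)(c1ccccc1)c1ccccc1)OCc1ccccc1 | starting material
5 | benzyl (E)-3-[2-methoxy-4-(methoxymethoxy)-6-(triisopropylsilyloxy)phenyl]prop-2-enoate | COc1cc(OCOC)cc(O[Si](C(C)C)(C(C)C)C(C)C)c1/C=C/C(=O)OCc1ccccc1 | intermediate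
6 | 3-[2-methoxy-4-(methoxymethoxy)-6-(triisopropylsilyloxy)phenyl]propanoic acid | COc1cc(OCOC)cc(O[Si](C(C)C)(C(C)C)C(C)C)c1CCC(=O)O | intermediate
7 | (S)-4-benzyloxazolidin-2-one | O=C1N[C@@H](Cc2ccccc2)CO1 | starting material
8 | mixed pivalic anhydride of 6 | COc1cc(OCOC)cc(O[Si](C(C)C)(C(C)C)C(C)C)c1CCC(=O)OC(=O)C(C)(C)C | intermediate
9 | (S)-4-benzyl-3-{3-[2-methoxy-4-(methoxymethoxy)-6-(triisopropylsilyloxy)phenyl]propanoyl}oxazolidin-2-one | COc1cc(OCOC)cc(O[Si](C(C)C)(C(C)C)C(C)C)c1CCC(=O)N1C(=O)OC[C@@H]1Cc1ccccc1 | intermediate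
10 | prenyl bromide (1-bromo-3-methylbut-2-ene) | CC(C)=CCBr | starting material
11 | sodium (Z)-enolate of 9 | COc1cc(OCOC)cc(O[Si](C(C)C)(C(C)C)C(C)C)c1C/C=C(\[O-])N1C(=O)OC[C@@H]1Cc1ccccc1.[Na+] | intermediate
12 | (S)-4-benzyl-3-{(2S)-2-[2-methoxy-4-(methoxymethoxy)-6-(triisopropylsilyloxy)benzyl]-5-methylhex-4-enoyl}oxazolidin-2-one | COc1cc(OCOC)cc(O[Si](C(C)C)(C(C)C)C(C)C)c1C[C@H](CC=C(C)C)C(=O)N1C(=O)OC[C@@H]1Cc1ccccc1 | intermediate
13 | S-ethyl (2S)-2-[2-methoxy-4-(methoxymethoxy)-6-(triisopropylsilyloxy)benzyl]-5-methylhex-4-enethioate | COc1cc(OCOC)cc(O[Si](C(C)C)(C(C)C)C(C)C)c1C[C@H](CC=C(C)C)C(=O)SCC | intermediate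
14 | (3S)-3-[2-methoxy-4-(methoxymethoxy)-6-(triisopropylsilyloxy)benzyl]-6-methylhept-5-en-2-one | COc1cc(OCOC)cc(O[Si](C(C)C)(C(C)C)C(C)C)c1C[C@H](CC=C(C)C)C(C)=O | intermediate
15 | (3S)-3-[2-methoxy-4-(methoxymethoxy)-6-(triisopropylsilyloxy)benzyl]-2,6-dimethylhept-5-en-2-ol | COc1cc(OCOC)cc(O[Si](C(C)C)(C(C)C)C(C)C)c1C[C@H](CC=C(C)C)C(C)(C)O | intermediate
16 | triethylsilyl ether of 15 | COc1cc(OCOC)cc(O[Si](C(C)C)(C(C)C)C(C)C)c1C[C@H](CC=C(C)C)C(C)(C)O[Si](CC)(CC)CC | intermediate
17 | N-methoxy-N-methylacetamide | CC(=O)N(C)OC | starting material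
18 | aryllithium from 16 (lithium on the ring carbon between OMe and OMOM) | COc1c([Li])c(OCOC)cc(O[Si](C(C)C)(C(C)C)C(C)C)c1C[C@H](CC=C(C)C)C(C)(C)O[Si](CC)(CC)CC | intermediate
19 | 1-[2-methoxy-6-(methoxymethoxy)-3-{(2S)-5-methyl-2-[2-(triethylsilyloxy)propan-2-yl]hex-4-en-1-yl}-4-(triisopropylsilyloxy)phenyl]ethan-1-one | COc1c(C(C)=O)c(OCOC)cc(O[Si](C(C)C)(C(C)C)C(C)C)c1C[C@H](CC=C(C)C)C(C)(C)O[Si](CC)(CC)CC | intermediate
20 | aryl trimethylsilyl ether corresponding to 21 | COc1c(C(C)=O)c(O[Si](C)(C)C)cc(O[Si](C(C)C)(C(C)C)C(C)C)c1C[C@H](CC=C(C)C)C(C)(C)O[Si](CC)(CC)CC | intermediate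
21 | 1-[6-hydroxy-2-methoxy-3-{(2S)-5-methyl-2-[2-(triethylsilyloxy)propan-2-yl]hex-4-en-1-yl}-4-(triisopropylsilyloxy)phenyl]ethan-1-one | COc1c(C(C)=O)c(O)cc(O[Si](C(C)C)(C(C)C)C(C)C)c1C[C@H](CC=C(C)C)C(C)(C)O[Si](CC)(CC)CC | intermediate
22 | 2,4-dihydroxybenzaldehyde | O=Cc1ccc(O)cc1O | starting material
23 | 2,4-bis(tert-butyldimethylsilyloxy)benzaldehyde | O=Cc1ccc(O[Si](C)(C)C(C)(C)C)cc1O[Si](C)(C)C(C)(C)C | intermediate
24 | [2,4-bis(tert-butyldimethylsilyloxy)phenyl]methanol | OCc1ccc(O[Si](C)(C)C(C)(C)C)cc1O[Si](C)(C)C(C)(C)C | intermediate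
25 | aryl methyl ketone carrying the ring B benzyl ether on O8a | COc1c(C(C)=O)c(OCc2ccc(O[Si](C)(C)C(C)(C)C)cc2O[Si](C)(C)C(C)(C)C)cc(O[Si](C(C)C)(C(C)C)C(C)C)c1C[C@H](CC=C(C)C)C(C)(C)O[Si](CC)(CC)CC | intermediate
26 | trifluoroacetyl ketone of 25 (4,4,4-trifluoro-1-arylbutane-1,3-dione) | COc1c(C(=O)CC(=O)C(F)(F)F)c(OCc2ccc(O[Si](C)(C)C(C)(C)C)cc2O[Si](C)(C)C(C)(C)C)cc(O[Si](C(C)C)(C(C)C)C(C)C)c1C[C@H](CC=C(C)C)C(C)(C)O[Si](CC)(CC)CC | intermediate
27 | alpha-diazoketone of ring A (O8a ring B benzyl ether, O7 TIPS, carbinol TES) | COc1c(C(=O)C=[N+]=[N-])c(OCc2ccc(O[Si](C)(C)C(C)(C)C)cc2O[Si](C)(C)C(C)(C)C)cc(O[Si](C(C)C)(C(C)C)C(C)C)c1C[C@H](CC=C(C)C)C(C)(C)O[Si](CC)(CC)CC | intermediate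
28 | (2S)-2-[2,4-bis(tert-butyldimethylsilyloxy)phenyl]-5-methoxy-6-{(2S)-5-methyl-2-[2-(triethylsilyloxy)propan-2-yl]hex-4-en-1-yl}-7-(triisopropylsilyloxy)chroman-4-one | COc1c(C[C@H](CC=C(C)C)C(C)(C)O[Si](CC)(CC)CC)c(O[Si](C(C)C)(C(C)C)C(C)C)cc2c1C(=O)C[C@@H](c1ccc(O[Si](C)(C)C(C)(C)C)cc1O[Si](C)(C)C(C)(C)C)O2 | intermediate
29 | (2S)-2-(2,4-dihydroxyphenyl)-7-hydroxy-6-[(2S)-2-(2-hydroxypropan-2-yl)-5-methylhex-4-en-1-yl]-5-methoxychroman-4-one | COc1c(C[C@H](CC=C(C)C)C(C)(C)O)c(O)cc2c1C(=O)C[C@@H](c1ccc(O)cc1O)O2 | target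

**Step count and risks**

Total step count: 17. Longest linear sequence: 15 (steps 1 to 11 and 14 to 17).

Steps most likely to fail:

1. Step 16. The carbenoid may be captured by the lone pair of O8a (or of the C5 methoxy oxygen) to give an oxonium ylide that rearranges by [1,2]-benzyl shift to a benzofuranone, or the catalyst may discriminate poorly between the two benzylic hydrogens. The fallback sets out from phenol 21 and aldehyde 23. The dilithium phenoxide-enolate of 21 (LiN(SiMe3)2, 2.2 equiv, THF, –78 °C) is added to 23 to give the aldol adduct, a beta-hydroxy ketone F1, as both carbinol epimers. Intramolecular Mitsunobu etherification (PPh3, DIAD, THF) then closes ring C at O1–C2 and should give 28 together with its C2 epimer, the (2R)-chromanone F2. The two are diastereomers because of the side-chain stereocenter and would be separated by chromatography, and the route is rejoined at 28.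

2. Step 10. Lithiation may be incomplete or stray to the benzylic CH2, and the hindered aryllithium may deprotonate the Weinreb amide instead of adding to it, returning the arene. The fallback sets out from 16: the same aryllithium 18 is quenched with DMF, a small electrophile without acidic hydrogens, to give the aldehyde F3. MeMgBr addition gives the secondary benzylic alcohol F4, and Dess–Martin periodinane oxidation returns the route to ketone 19.

3. Step 17. Phenoxides formed at O7, O2' and O4' under fluoride may open ring C by retro-oxa-Michael reaction and erode C2, and slow cleavage of the tertiary TES ether would prolong that exposure. The fallback sets out from 28 and splits the deprotection into two orthogonal operations. KHF2 in MeOH at rt, which is selective for phenolic silyl ethers, should give the triphenol that still carries the TES carbinol F5. The TES ether is then removed with AcOH/THF/H2O at rt, and the route is rejoined at target 29.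

**Further compounds**

F1 | step 16 | beta-hydroxy ketone from aldol addition of 21 to 23 (carbinol epimers) | COc1c(C(=O)CC(O)c2ccc(O[Si](C)(C)C(C)(C)C)cc2O[Si](C)(C)C(C)(C)C)c(O)cc(O[Si](C(C)C)(C(C)C)C(C)C)c1C[C@H](CC=C(C)C)C(C)(C)O[Si](CC)(CC)CC
F2 | step 16 | (2R) epimer of 28 | COc1c(C[C@H](CC=C(C)C)C(C)(C)O[Si](CC)(CC)CC)c(O[Si](C(C)C)(C(C)C)C(C)C)cc2c1C(=O)C[C@H](c1ccc(O[Si](C)(C)C(C)(C)C)cc1O[Si](C)(C)C(C)(C)C)O2
F3 | step 10 | 2-methoxy-6-(methoxymethoxy)-3-{(2S)-5-methyl-2-[2-(triethylsilyloxy)propan-2-yl]hex-4-en-1-yl}-4-(triisopropylsilyloxy)benzaldehyde | COc1c(C=O)c(OCOC)cc(O[Si](C(C)C)(C(C)C)C(C)C)c1C[C@H](CC=C(C)C)C(C)(C)O[Si](CC)(CC)CC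
F4 | step 10 | 1-aryl-ethan-1-ol from F3 (carbinol epimers) | COc1c(C(C)O)c(OCOC)cc(O[Si](C(C)C)(C(C)C)C(C)C)c1C[C@H](CC=C(C)C)C(C)(C)O[Si](CC)(CC)CC
F5 | step 17 | (2S)-2-(2,4-dihydroxyphenyl)-7-hydroxy-5-methoxy-6-{(2S)-5-methyl-2-[2-(triethylsilyloxy)propan-2-yl]hex-4-en-1-yl}chroman-4-one | COc1c(C[C@H](CC=C(C)C)C(C)(C)O[Si](CC)(CC)CC)c(O)cc2c1C(=O)C[C@@H](c1ccc(O)cc1O)O2
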